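3 questions are put to Thursday's and Saturday's flasks.

- which of the two ends with the longer chains by the average number of monomer units in a chain (chains begun, living or dead) ("neither" if they lie within 10%) (Thursday's / Saturday's / neither)
- average number of monomer units in a chain (chains begun, living or dead) at the end, Thursday's
- average number of monomer units in a chain (chains begun, living or dead) at the end, Saturday's

    J + E → G + D (k1 = 0.298 M⁻¹ min⁻¹)
    J + G → D + G, rate k2*[G]*[J] (k2 = 2.50 M⁻¹ min⁻¹)
    D + G → J + G, rate k3*[G] as long as [D] is above zero (k3 = 0.0747 min⁻¹)
    L + J → L.J (k4 = 0.0339 M⁻¹ min⁻¹)

common to all: J 0.20 M; L 0.0400 M; time 30 h

| run | E |
|---|---|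
| Thursday's | 1.0 mM |
| Saturday's | 0.25 mM |

- the average divides the monomer in chains by the number of chains begun, living and dead together
- run time (Thursday's): 30 h

- Living ends add J in proportion to its level and give it back at a steady rate. By these two steps, J comes to rest where they balance, at the ratio of the unzipping constant to the adding constant, 0.0299 M, the equilibrium monomer level.
- A first estimate counts one chain per unit of E and subtracts that level and the charge of L from the charge of J. What remains is the room, the J available to chains: 0.130 M. Room over E gives 130 for Thursday's and 520 for Saturday's.
- One objection is that ends need time to form, but E's half-life at charged J is 11.6 min, shorter than the filling times below.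
- A stronger objection is that chains need time to fill the room. The approach is pseudo-first-order in the ends, with a half-life of 4.62 h on Thursday's and a longer 18.5 h on Saturday's, against a run of 30 h.
- The unfilled part of the room at the end is 1.11% on Thursday's and 32.5% on Saturday's. The estimates become 129 and 352.
- A last objection is that L slows as J falls, although its half-life at the charge is 1.7 h. Replacing Thursday's J curve by its mean, 0.0588 M, leaves 2.77% of L, which lifts Thursday's estimate to 130. Saturday's mean is higher, 0.108 M, and leaves 0.137%, so its estimate stands.
- The forecast names Saturday's, with 130 and 355, slightly above this reckoning for Saturday's, and says “relaxation is slower” there.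
- The simulation gives Saturday's, with 130 for Thursday's and 356 for Saturday's.
- Saturday's chains are longer, and the main reason is the difference in the charge of E: at Thursday's charge, Saturday's flask gives 130 in place of 356. Room over E for Saturday's is 520, and that flask stands at 520 after 300 h. A neighbour of Thursday's charged with 0.024 M of L has a room of 0.146 M, which over Thursday's E gives 146, and that flask ends at 145.

The numbers stand for no real mixture; the flask was simulated.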